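**Assumptions**
- Genipin (natural, 1R,4aS,7aS) is commercially available. Its C5/C9 cis-fusion and absolute configuration match the target; I checked this by comparing chirality at C1, C5 and C9 in the two SMILES.
- The C1 lactol of genipin-derived intermediates equilibrates between anomers by ring–chain tautomerism. The final acylation must therefore deliver the anomer with O-isovalerate cis to H-9. I assume this anomer is the major or separable one.
- Numbering is iridoid-style: C1 acylal, C3=C4 enol ether, C11 = CH2OH on C4, C10 = CH2O on C8.

**Retrosynthesis**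
1. The target is revealed by a final neutral desilylation of the 1-O-isovaleryl, 10-O-(Z)-coumaroyl compound carrying C11-OTIPS and an aryl-OTIPS.
2. The 7β-OH, 8α-OH and the C10 (Z)-coumarate come from one new Payne-rearrangement/carboxylate-opening cascade. It starts from the 7β,8β-epoxy-10-ol. C8 is set by inversion in the Payne step.
3. The epoxy alcohol comes from genipin, which already contains the cis-fused cyclopenta[c]pyran core and the C1, C5 and C9 stereocenters. The sequence is convex-face epoxidation, C4-CO2Me → CH2OH, silyl-group swaps, and lactol isovalerylation.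
4. No carbocycle or pyran ring is built. The only ring formed is the epoxide, which is transposed to the 8,10-spiro-epoxide and opened.
5. The (Z)-4-TIPSO-cinnamic acid is made separately from 4-hydroxybenzaldehyde by Still–Gennari olefination.

## Route

**Step 1**
Reactants: 1, 4-hydroxybenzaldehyde
Product: 2, 4-(triisopropylsilyloxy)benzaldehyde
Conditions: TIPSCl, imidazole, DMF, rt
Reagents that add atoms: TIPSCl, CC(C)[Si](Cl)(C(C)C)C(C)C
Why: Silylation of the phenol makes it inert to the base, carbonate and Pd-free conditions used later.

**Step 2**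
Reactants: 2; 3, methyl bis(2,2,2-trifluoroethyl)phosphonoacetate
Product: 4, methyl (Z)-3-(4-TIPSO-phenyl)acrylate
Conditions: 3, KHMDS, 18-crown-6, THF, −78 °C
Reagents that add atoms: none (3 is the reactant)
Why: Still–Gennari Horner–Wadsworth–Emmons olefination of an aryl aldehyde gives the Z-cinnamate kinetically.

**Step 3**
Reactants: 4
Product: 5, (Z)-3-(4-TIPSO-phenyl)acrylic acid
Conditions: LiOH·H2O, THF/H2O, 0 °C → rt, in the dark; KHSO4 work-up
Reagents that add atoms: water, O (hydroxide oxygen ends up in the acid)
Why: Saponification under mild conditions preserves the Z alkene and the aryl TIPS ether.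

**Step 4**
Reactants: 6, genipin
Product: 7, 10-O-TBS-genipin
Conditions: TBSCl (1.05 equiv), imidazole, CH2Cl2/DMF, 0 °C
Reagents that add atoms: TBSCl, CC(C)(C)[Si](C)(C)Cl
Why: The unhindered primary allylic OH silylates faster than the hemiacetal OH. Minor bis-silylation is separable.

**Step 5**
Reactants: 7
Product: 8, 1-O-TES-10-O-TBS-genipin
Conditions: TESOTf, 2,6-lutidine, CH2Cl2, −78 °C
Reagents that add atoms: TESOTf, CC[Si](CC)(CC)OS(=O)(=O)C(F)(F)F
Why: Capping the lactol prevents hydride ring-opening in step 7. TES is the most labile group of the set, so it can be removed first later.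

**Step 6**
Reactants: 8
Product: 9, 7β,8β-epoxide
Conditions: mCPBA, NaHCO3, CH2Cl2, 0 °C
Reagents that add atoms: mCPBA, OOC(=O)c1cccc(Cl)c1
Why: Electrophilic epoxidation of the trisubstituted C7=C8 alkene occurs on the convex face, the same face as H-5 and H-9 of the cis-fused bicycle. This sets C7 (β-O). The vinylogous-carbonate C3=C4 is deactivated by the C4 ester and is untouched.

**Step 7**
Reactants: 9
Product: 10, C11 alcohol (C4-CH2OH)
Conditions: DIBAL-H (4.5 equiv), CH2Cl2, −78 → −20 °C; Rochelle salt work-up
Reagents that add atoms: none (hydride only)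
Why: DIBAL reduces the deactivated vinylogous ester through the aldehyde to the allylic alcohol. The silyl ethers, the silyl acetal and the hindered tertiary epoxide survive at low temperature. The epoxide is installed first because the product enol ether would be far more reactive to peracid than C7=C8.

**Step 8**
Reactants: 10
Product: 11, C11-OTIPS ether
Conditions: TIPSCl, imidazole, DMF, rt
Reagents that add atoms: TIPSCl, CC(C)[Si](Cl)(C(C)C)C(C)C
Why: Silylation of the only free OH. The chloride is used rather than the triflate to avoid Lewis-acid rearrangement of the epoxide. TIPS is chosen so that the C10-TBS can later be removed selectively.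

**Step 9**
Reactants: 11
Product: 12, lactol (C1-OH, anomeric mixture)
Conditions: TBAF·3H2O (1.1 equiv), AcOH (2 equiv), THF, −20 °C, 15 min; use crude immediately
Reagents that add atoms: none
Why: The anomeric TES ether is far more fluoride-labile than the primary TBS and TIPS ethers. The buffer protects the epoxide and the enol ether. The lactol is used at once to avoid ring-opening and β-elimination of the C11 silyloxy group.

**Step 10**
Reactants: 12
Product: 13, 1-O-isovaleryl acylal (natural anomer, O cis to H-9; the minor anomer is removed by chromatography)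
Conditions: isovaleryl chloride (1.5 equiv), pyridine, DMAP (cat.), CH2Cl2, −20 → 0 °C
Reagents that add atoms: isovaleryl chloride, CC(C)CC(=O)Cl
Why: Acylation of the lactol alkoxide under Curtin–Hammett ring–chain equilibration. The anomeric effect is expected to favour the axial, natural C1 configuration. This is the only step that sets C1.

**Step 11**
Reactants: 13
Product: 14, epoxy alcohol (C10-OH)
Conditions: TBAF, AcOH (1:1), THF, 0 °C
Reagents that add atoms: none
Why: The buffered fluoride removes the primary TBS selectively over TIPS. The acylal and the epoxide survive, and no HF is used, so no fluorohydrin forms.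

**Step 12**
Reactants: 14; 5 as its pre-formed, dried cesium carboxylate
Product: 15, 7β-OH, 8α-OH, 10-O-(Z)-4-TIPSO-cinnamate
Conditions: Cs salt of 5 (3 equiv), Cs2CO3 (0.3 equiv), DMF, 4 Å MS, 50 °C, in the dark
Reagents that add atoms: none beyond 5
Why: Proposed new method: a base-catalysed Payne rearrangement/carboxylate SN2 opening cascade, run as one pot on a cis-fused cyclopentene-oxide 2,3-epoxy alcohol with an acid-sensitive Z-cinnamate as the nucleophile.
- The C10 alkoxide attacks C8 from the concave face, anti to the epoxide C–O bond, giving the 8,10-spiro-epoxide and a C7 alkoxide that is protonated by substrate.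
- Cs carboxylate then opens the spiro-epoxide at the primary C10 (neopentyl-type, but fast for an epoxide). This is irreversible and drives Curtin–Hammett conversion.
- The released tertiary C8 alkoxide is the chain-propagating base, so only catalytic Cs2CO3 is needed. The net result is inversion at C8 (8α-OH, C10 β), retention at C7 (7β-OH), and the coumarate installed on C10 without an activated Z-acid.
- The carboxylate does not attack the strained cyclopentene oxide at C7 or C8.
- The closest known reactions are Payne rearrangement with thiolate or azide trapping and Cs-carboxylate opening of terminal epoxides.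

**Step 13**
Reactants: 15
Product: 16, luzonoid D
Conditions: HF·pyridine, excess pyridine, THF, 0 °C → rt, 24 h, in the dark
Reagents that add atoms: none
Why: Buffered HF cleaves the aryl-TIPS and C11-TIPS ethers under near-neutral conditions. No epoxide remains, and the acylal, Z-cinnamate and enol ether are retained.

## Compound list
1 | 4-hydroxybenzaldehyde | O=Cc1ccc(O)cc1 | starting material
2 | 4-(TIPSO)benzaldehyde | O=Cc1ccc(O[Si](C(C)C)(C(C)C)C(C)C)cc1 | intermediate
3 | methyl bis(2,2,2-trifluoroethyl)phosphonoacetate | COC(=O)CP(=O)(OCC(F)(F)F)OCC(F)(F)F | starting material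
4 | methyl (Z)-3-(4-TIPSO-phenyl)acrylate | COC(=O)/C=C\c1ccc(O[Si](C(C)C)(C(C)C)C(C)C)cc1 | intermediate
5 | (Z)-3-(4-TIPSO-phenyl)acrylic acid | OC(=O)/C=C\c1ccc(O[Si](C(C)C)(C(C)C)C(C)C)cc1 | intermediate
6 | genipin | COC(=O)C1=CO[C@H]([C@H]2[C@@H]1CC=C2CO)O | starting material
7 | 10-O-TBS-genipin | COC(=O)C1=CO[C@H]([C@H]2[C@@H]1CC=C2CO[Si](C)(C)C(C)(C)C)O | intermediate
8 | 1-O-TES-10-O-TBS-genipin | COC(=O)C1=CO[C@H]([C@H]2[C@@H]1CC=C2CO[Si](C)(C)C(C)(C)C)O[Si](CC)(CC)CC | intermediate
9 | 7β,8β-epoxide of 8 | COC(=O)C1=CO[C@H]([C@H]2[C@@H]1C[C@@H]3O[C@]23CO[Si](C)(C)C(C)(C)C)O[Si](CC)(CC)CC | intermediate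
10 | C11-alcohol | OCC1=CO[C@H]([C@H]2[C@@H]1C[C@@H]3O[C@]23CO[Si](C)(C)C(C)(C)C)O[Si](CC)(CC)CC | intermediate
11 | C11-OTIPS ether | CC(C)[Si](C(C)C)(C(C)C)OCC1=CO[C@H]([C@H]2[C@@H]1C[C@@H]3O[C@]23CO[Si](C)(C)C(C)(C)C)O[Si](CC)(CC)CC | intermediate
12 | lactol, C1 anomeric mixture | CC(C)[Si](C(C)C)(C(C)C)OCC1=COC(O)[C@H]2[C@@H]1C[C@@H]3O[C@]23CO[Si](C)(C)C(C)(C)C | intermediate
13 | 1-O-isovaleryl epoxide, 10-OTBS | CC(C)CC(=O)O[C@@H]1OC=C(CO[Si](C(C)C)(C(C)C)C(C)C)[C@H]2C[C@@H]3O[C@]3(CO[Si](C)(C)C(C)(C)C)[C@@H]12 | intermediate
14 | epoxy alcohol (C10-OH) | CC(C)CC(=O)O[C@@H]1OC=C(CO[Si](C(C)C)(C(C)C)C(C)C)[C@H]2C[C@@H]3O[C@]3(CO)[C@@H]12 | intermediate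
15 | coumarate diol, silylated | CC(C)CC(=O)O[C@@H]1OC=C(CO[Si](C(C)C)(C(C)C)C(C)C)[C@H]2C[C@H](O)[C@](O)(COC(=O)/C=C\c3ccc(O[Si](C(C)C)(C(C)C)C(C)C)cc3)[C@@H]12 | intermediate
16 | luzonoid D | CC(C)CC(=O)O[C@@H]1OC=C(CO)[C@H]2C[C@H](O)[C@](O)(COC(=O)/C=C\c3ccc(O)cc3)[C@@H]12 | target

## Totals
Total step count: 13 (3 for the acid fragment, 10 from genipin). The longest linear sequence is 10 steps, starting from genipin.

**Three steps most likely to fail**
1. **Step 12 (the new Payne/carboxylate cascade).** The base could cause acyl migration or cleavage of the C1 acylal, or the Payne equilibrium could be too slow.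
   - Fallback (known chemistry): take 11 through TBS removal with the C1-OTES still on, then do a Payne–hydrolysis (K2CO3, aqueous dioxane) to give the 7,8,10-triol. Acylate the primary C10-OH selectively with the mixed anhydride of 5 (Yamaguchi), then remove TES and acylate C1. This is the reverse order of bond formation.
2. **Step 10 (lactol isovalerylation).** The anomer ratio or the stability of the lactol could be poor.
   - Fallback (known chemistry): use a dynamic kinetic enzymatic anomeric acylation of lactol 12 with vinyl isovalerate and a lipase, followed by separation of anomers.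
3. **Step 6 (convex-face epoxidation).** A substantial α-epoxide could form and carry the wrong C7/C8 configuration through the Payne step.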